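## The problem

Compound 25 is a (3R)-isoflavan. Ring A (C4a to C8a) is a resorcinol unit with a free hydroxyl at C7 and a prenyl group at C8. Ring B (C1' to C6') carries a free hydroxyl at C2' and a 2,2-dimethyl-2H-pyran fused across C3'–C4'. The arenes are joined through C2–C3–C4: C3 is bonded directly to C1', C4 to C4a, and C2 to O1 on C8a.

The only stereocentre, C3, is a benzylic methine with no heteroatom and no neighbouring stereocentre, so it must be set by a catalyst or reagent. It stays configurationally safe only while neither C2 nor C4 is a carbonyl carbon.

The prenyl alkene (ortho to the C7 hydroxyl) and the chromene alkene exclude hydrogenation, hence asymmetric reduction of an isoflavene and benzyl ethers. They also exclude electrophilic halogenation once the prenyl group is present (haloetherification) and strong acid (cyclisation to a dimethylchroman, addition to the chromene).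

Three phenolic oxygens must be told apart. Only the C8a oxygen may attack C2, because the C2' oxygen is placed to close a five-membered ring on the same carbon. Ring A carries four contiguous substituents (C4a chain, C8a–O, C8 prenyl, C7–O), which no simple electrophilic substitution delivers cleanly.

The enabling feature is the 1,2-diarylethyl pattern. C3 bears ring B directly and ring A one carbon away through C4, and C2 is a single carbon on C3. A vinylboron ate complex can supply C3 and C4, take ring B onto C3 by a 1,2-shift from boron and ring A onto C4 from an aryl halide, and leave boron on C3 exactly where C2 must be attached. The ortho oxygens help: the C2' oxygen (as its MOM ether) directs metalation of ring B to C1', and the C8a oxygen is the later ring-closing nucleophile.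

## Retrosynthesis

**25 from 24.** The last operation only frees the C2' hydroxyl from its methoxymethyl (MOM) ether; no skeletal bond is cut. The MOM group is kept to the end because it directs the ring B metalation and blocks the C2' oxygen during pyran closure. The forward step needs an acid mild enough for the prenyl and chromene groups.

**24 from 23 and 22.** The pyran is opened at O1–C2, giving the acyclic 2,3-diarylpropan-1-ol 23 with free ring A phenols, and behind it the bis-silyl ether 22. Cutting O1–C8a instead would require an aryl C–O coupling at the most hindered position of ring A. Cutting at C2 asks only for a 6-exo etherification of a primary alcohol, with no carbonyl next to C3. The forward reaction (fluoride, then Mitsunobu closure) requires that the C8a oxygen be unmasked while the C2' oxygen stays protected, which fixes the protecting-group pattern: silyl on ring A, MOM on ring B.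

**22 from 21 and 19.** C2 is removed by cutting C2–C3 back to a C3–B bond. Alcohol 22 comes from the primary boronic ester 21 by oxidation, and 21 from the secondary benzylic boronic ester 19 by one-carbon Matteson homologation, which proceeds with retention at C3. This is preferred to carrying C2 as a carbonyl carbon, because C3 is then never alpha to a carbonyl group. Precursor 19 contains only C3 and C4 between the rings.

**19 from 15, 16 and 17.** The key disconnection cuts C3–C1' and C4–C4a together, giving vinylboronic acid pinacol ester 16, ring B aryllithium 17 and ring A aryl bromide 15. Cutting only one of these bonds would need a stereodefined two-carbon partner made separately. The three-component coupling takes C3 and C4 from a commodity reagent and sets C3 catalytically.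

The polarity is dictated by the structure. The migrating group ends on the boron-bearing carbon (C3), so ring B must be the nucleophile and ring A the electrophile. This suits both fragments: the MOM ether of ring B directs lithiation to C1', while ring A, with a silyl ether ortho to the reacting carbon, is safer as a bromide than as an aryllithium prone to silyl migration. The forward reaction must control the face of the vinyl group, tolerate an ortho substituent on each partner, and leave the prenyl and chromene alkenes alone.

**17 from 6, 5, 3, 1 and 2.** Aryllithium 17 comes from MOM ether 6 by directed ortho-metalation, and 6 from chromenol 5. The arene of ring B is not taken from a phenol but built from cyclohexane-1,3-dione 1 and prenal 2 (formal [3+3] annulation to 3, then dehydrogenative aromatisation). This places the hydroxyl next to the pyran ring fusion carbon without ambiguity, whereas direct chromenylation of a resorcinol would favour the other orientation.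

**15 from 14, 13, 11, 8, 9 and 7.** The four contiguous substituents of ring A are installed by two directed metalations on 1,3-bis(methoxymethoxy)benzene 8, made from resorcinol 7. The first, between the two MOM ethers, introduces the prenyl group from bromide 9 to give 11. The second, at a position ortho to one MOM ether, introduces bromine to give 13; the symmetry of 11 makes its two ortho positions equivalent. Electrophilic bromination of a prenylated phenol was rejected: the prenyl alkene would compete through bromoetherification, and ortho and para positions would be hard to distinguish. Delivering bromine to a carbanion avoids both problems. The MOM groups of 13 are then exchanged for silyl groups (14, then 15) so that ring A oxygens can later be freed by fluoride in the presence of the ring B MOM ether.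

## Roads not taken

**Alternative 1:** Cut C4–C4a and O1–C2, creating C3 by protonation. 2-Prenylresorcinol A3 and the 2-arylacrolein A2 would react under chiral primary-amine iminium catalysis. The steps are Friedel–Crafts conjugate addition of the resorcinol carbon to the acrolein CH2, enantioselective protonation of the enamine at C3, and capture of the aldehyde by the C8a hydroxyl to give lactol A1.

- Merits: it is the shortest route conceivable. Two skeletal bonds, the pyran ring and the stereocentre form in one operation. A3 needs no protecting groups and its symmetry removes any regiochemical question. The ring oxygen is automatically the C8a oxygen, which the chosen plan must arrange through steps 7, 8 and 12. In step count and atom economy this road is clearly better.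
- Weak points: C3 is created by proton transfer alpha to an aldehyde and alpha to an aryl group. A1 equilibrates with its open hydroxy-aldehyde, so the amine and acid that create the stereocentre can erase it through the same enamine. A2, with an ortho-alkoxy aryl group, is a hindered, polymerisation-prone acceptor needing several steps from 6. Removing the lactol oxygen needs either ionic reduction with a silane and acid (a threat to both alkenes) or reduction to the diol and Mitsunobu closure, which is the end game of the chosen plan anyway.
- Comparison: the chosen plan sets against the shorter sequence a stereocentre formed at a carbon with no acidifying neighbour, by a catalyst whose selectivity does not rest on a proton transfer, and untouched by every later step.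

**Alternative 2:** Cut C3–C4 with the C2' oxygen temporarily tied to C4 as a benzylic ether. A chiral dirhodium tetracarboxylate would decompose aryldiazoacetate A5, and the carbene at C3 would insert into the benzylic C4–H bond, giving the cis-dihydrobenzofuran A4. The furan ring is not part of 25.

- Merits: intramolecular insertion of donor/acceptor carbenes into benzylic ether C–H bonds is among the most dependable enantioselective C–C bond formations. C2 is already present as the ester carbon. In predictability of enantiocontrol on a hindered substrate this road is probably superior to an intermolecular three-component coupling with two ortho-substituted partners.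
- Weak points: A5 carries two nucleophilic alkenes, the prenyl group and the chromene, and the chromene sits on the ring that bears the carbene; both are classic carbene traps. The C4–O bond of the temporary ring must later be cleaved reductively without hydrogenolysis, leaving ionic hydrogenation or dissolving metal, both harsh on the alkenes and on a readily ionised 2,4-dioxygenated benzylic ether. Between insertion and ester reduction C3 is benzylic and alpha to an ester, and once C4 is deoxygenated any cis-to-trans epimerisation becomes loss of absolute configuration. The sequence is linear and builds a ring only to destroy it.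
- Comparison: the chosen plan is convergent and forms no bond that must be broken again. It must accept less certain catalyst control in exchange.

**Alternative 3:** Cut C3–C4 and O1–C2 at the acyl level. Fluoride would release the ring A ortho-quinone methide A7. A chiral azolium enolate, generated by an N-heterocyclic carbene from the activated ring B arylacetic ester A8, would add to the methide carbon (C4) and then acylate the phenoxide, closing lactone A6.

- Merits: ring, two bonds and stereocentre form in one step. The ring oxygen is by construction the C8a oxygen, so the oxygen-differentiation problem and the Mitsunobu step of the chosen plan disappear. No metal is needed. In economy of ring construction this road is as good or better.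
- Weak points: C4 is unsubstituted, so A7 is a highly reactive methide prone to oligomerisation. The only new stereocentre lies on the enolate carbon, so selectivity depends on enolate geometry and facial shielding alone. In A6, C3 is benzylic and alpha to a lactone carbonyl, the most epimerisable situation possible, under the basic conditions of its own formation. The lactone carbonyl must still become CH2, through lactol and silane with Lewis acid (alkenes at risk) or through diol and Mitsunobu closure, which gives back the steps saved. The precursors of A7 and A8 are not shorter to make than 15 and 6.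
- Comparison: the chosen plan answers with a C3 that is never alpha to a carbonyl, with C2 introduced at the alcohol oxidation level, and with fragment syntheses based on directed metalation.

Key step: step 9

Assumption: the antipode of the C2-symmetric ferrocenyl bisphosphine used in step 9 is the one that leads to (R)-19; the sense of induction is to be fixed in a calibration run, and both antipodes are available, so this is a choice of reagent and not a change of route.

## Route

Isoflavan numbering is used throughout. TBS is tert-butyldimethylsilyl, MOM is methoxymethyl, Bpin is the pinacol boronic ester.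

Step 1
Reactants: 1 cyclohexane-1,3-dione; 2 3-methylbut-2-enal (prenal)
Product: 3 2,2-dimethyl-7,8-dihydro-2H-chromen-5(6H)-one
Conditions: ethylenediammonium diacetate (10 mol%), MeOH, rt
Reagents that add atoms: none
Why: Knoevenagel condensation gives a 1-oxatriene that closes by 6π-oxa-electrocyclisation (formal [3+3] annulation). Building ring B from the dione fixes the positions of the future C2' oxygen and the pyran oxygen.

Step 2
Reactants: 3 2,2-dimethyl-7,8-dihydro-2H-chromen-5(6H)-one
Product: 5 2,2-dimethyl-2H-chromen-5-ol, via alpha-selanyl ketone 4 (not isolated)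
Conditions: LiN(i-Pr)2, THF, −78 °C; PhSeCl, −78 °C; then H2O2 (30% aq., excess), pyridine, CH2Cl2, 0 °C → rt
Reagents that add atoms: none
Why: Kinetic deprotonation of the vinylogous ester at the alpha' carbon and selenenylation give 4; oxidation at selenium, syn-elimination (selenoxide elimination) and tautomerisation aromatise the ring. Excess peroxide takes the selenium by-product to the seleninic acid so that it cannot add to the pyran alkene.

Step 3
Reactants: 5 2,2-dimethyl-2H-chromen-5-ol
Product: 6 5-(methoxymethoxy)-2,2-dimethyl-2H-chromene
Conditions: MOMCl, i-Pr2NEt, CH2Cl2, 0 °C → rt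
Reagents that add atoms: chloromethyl methyl ether (MOMCl), COCCl
Why: O-alkylation of the phenol under amine base. The MOM ether protects the C2' oxygen through the pyran closure and directs the metalation in step 9.

Step 4
Reactants: 7 resorcinol
Product: 8 1,3-bis(methoxymethoxy)benzene
Conditions: MOMCl (2.4 equiv), i-Pr2NEt, CH2Cl2, 0 °C → rt
Reagents that add atoms: chloromethyl methyl ether (MOMCl), COCCl
Why: Double O-alkylation of both phenols; the two MOM ethers are the directing groups for steps 5 and 6.

Step 5
Reactants: 8 1,3-bis(methoxymethoxy)benzene; 9 1-bromo-3-methylbut-2-ene (prenyl bromide)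
Product: 11 1,3-bis(methoxymethoxy)-2-(3-methylbut-2-en-1-yl)benzene, via 2-lithiated arene 10 (not isolated)
Conditions: n-BuLi, THF, 0 °C → rt; CuI (10 mol%), then 9, −78 °C → rt
Reagents that add atoms: none
Why: Directed ortho-metalation: the position between two MOM ethers is the most acidic and is lithiated exclusively. Copper-catalysed SN2 allylation then gives the linear prenyl arene, attack at the tertiary allyl terminus being sterically disfavoured.

Step 6
Reactants: 11 1,3-bis(methoxymethoxy)-2-(3-methylbut-2-en-1-yl)benzene
Product: 13 1-bromo-2,4-bis(methoxymethoxy)-3-(3-methylbut-2-en-1-yl)benzene, via 4-lithiated arene 12 (not isolated)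
Conditions: n-BuLi, TMEDA, Et2O, 0 °C; BrCl2C–CCl2Br, −78 °C → rt
Reagents that add atoms: 1,2-dibromo-1,1,2,2-tetrachloroethane, ClC(Cl)(Br)C(Cl)(Cl)Br
Why: Second directed ortho-metalation; the two remaining ortho positions of 11 are equivalent by symmetry, so one aryllithium forms, and MOM-coordinated ring metalation is expected to outrun deprotonation of the benzylic-allylic CH2. Bromine is transferred to the carbanion from a reagent that does not attack alkenes, so the prenyl double bond never meets electrophilic bromine.

Step 7
Reactants: 13 1-bromo-2,4-bis(methoxymethoxy)-3-(3-methylbut-2-en-1-yl)benzene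
Product: 14 4-bromo-2-(3-methylbut-2-en-1-yl)benzene-1,3-diol
Conditions: HCl (conc. aq., cat.), MeOH, rt → 40 °C
Reagents that add atoms: none
Why: Acid-catalysed acetal exchange with methanol removes both MOM groups. Dilute acid near room temperature is the usual window in which an ortho-prenyl phenol does not yet cyclise to the chroman.

Step 8
Reactants: 14 4-bromo-2-(3-methylbut-2-en-1-yl)benzene-1,3-diol
Product: 15 1-bromo-2,4-bis[(tert-butyldimethylsilyl)oxy]-3-(3-methylbut-2-en-1-yl)benzene
Conditions: TBSCl, imidazole, DMF, rt → 40 °C
Reagents that add atoms: tert-butyldimethylsilyl chloride (TBSCl), CC(C)(C)[Si](C)(C)Cl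
Why: Imidazole-promoted silylation of both phenols. The silyl ethers are orthogonal to the ring B MOM ether, so fluoride in step 12 frees the C8a oxygen while the C2' oxygen stays masked.

Step 9
Reactants: 6 5-(methoxymethoxy)-2,2-dimethyl-2H-chromene; 16 vinylboronic acid pinacol ester; 15 1-bromo-2,4-bis[(tert-butyldimethylsilyl)oxy]-3-(3-methylbut-2-en-1-yl)benzene
Product: 19 2-[(1R)-2-{2,4-bis[(tert-butyldimethylsilyl)oxy]-3-(3-methylbut-2-en-1-yl)phenyl}-1-[5-(methoxymethoxy)-2,2-dimethyl-2H-chromen-6-yl]ethyl]-4,4,5,5-tetramethyl-1,3,2-dioxaborolane, via ring B aryllithium 17 (not isolated), via lithium vinylboronate complex 18 (not isolated)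
Conditions: 6 (1.3 equiv), n-BuLi (1.2 equiv), Et2O, 0 °C → rt; 16 (1.2 equiv), 0 °C → rt; solvent switch to THF; 15 (1.0 equiv), Pd(OAc)2 (3 mol%), 2,2′-bis[(dimethylamino)(phenyl)methyl]-1,1′-bis(diphenylphosphino)ferrocene (single antipode, MandyPhos type, 3.6 mol%), NaOTf (2 equiv), 60 °C
Reagents that add atoms: none
Why: The MOM ether directs n-BuLi to the only free ortho position of 6 (C1' of the isoflavan), and the resulting 17 adds to the boron of 16 to give the four-coordinate boronate 18. Pd(OAc)2 and the bisphosphine give zerovalent palladium, which inserts into the C4a–Br bond of 15; NaOTf removes bromide so that the cationic divalent arylpalladium can bind the vinyl group of 18. Palladium-induced 1,2-metallate rearrangement then moves ring B from boron to the alpha carbon (C3) anti to palladium, which bonds to the beta carbon (C4), and reductive elimination joins C4 to C4a and returns zerovalent palladium. The closest known reaction type is the palladium-catalysed enantioselective conjunctive cross-coupling of vinylboron ate complexes with aryl halides in the presence of a triflate salt, applied here to two ortho-substituted partners. No ring is closed. The C3 stereocentre is set by the chiral bisphosphine, which decides the face of the vinylboronate that binds palladium, and the antipode is chosen to give (R). The step needs conjunctive coupling to win over direct Suzuki-type transfer and beta-hydride elimination, and needs the prenyl and chromene alkenes to stay out: only the boronate-activated vinyl group is nucleophilic enough to engage arylpalladium, the electron-rich ring B migrates readily, and the chelating bisphosphine favours reductive elimination. Using less n-BuLi than 6 leaves no butyllithium to form a competing butylboronate, and because 17 is consumed by 16 before 15 is added, no bromine–lithium exchange on 15 can occur.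

Step 10
Reactants: 19 the (R)-secondary boronic ester from step 9
Product: 21 2-[(2R)-3-{2,4-bis[(tert-butyldimethylsilyl)oxy]-3-(3-methylbut-2-en-1-yl)phenyl}-2-[5-(methoxymethoxy)-2,2-dimethyl-2H-chromen-6-yl]propyl]-4,4,5,5-tetramethyl-1,3,2-dioxaborolane, via chloromethyl boronate complex 20 (not isolated)
Conditions: ICH2Cl (3 equiv), n-BuLi (2.5 equiv), THF, −78 °C → rt
Reagents that add atoms: chloroiodomethane, ClCI
Why: Matteson homologation: LiCH2Cl, formed in situ by iodine–lithium exchange, adds to boron at −78 °C to give 20, and on warming the secondary alkyl group migrates from boron to carbon with loss of chloride and with retention at C3, inserting C2. The shift occurs only after the carbenoid has decayed, so the less hindered product is not homologated a second time.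

Step 11
Reactants: 21 the (R)-primary boronic ester from step 10
Product: 22 (2R)-3-{2,4-bis[(tert-butyldimethylsilyl)oxy]-3-(3-methylbut-2-en-1-yl)phenyl}-2-[5-(methoxymethoxy)-2,2-dimethyl-2H-chromen-6-yl]propan-1-ol
Conditions: NaBO3·4H2O, THF/H2O (1:1), rt
Reagents that add atoms: sodium perborate tetrahydrate (NaBO3·4H2O; dimeric peroxoborate, water of crystallisation omitted), [Na+].[Na+].O[B-]1(O)OO[B-](O)(O)OO1
Why: Oxidation of the primary C–B bond by peroxide-type 1,2-shift from boron to oxygen; C3 is not a reacting centre. The nearly neutral perborate medium spares the aryl silyl ethers, and partial loss would not matter because step 12 removes them.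

Step 12
Reactants: 22 the (R)-bis-silyl alcohol from step 11
Product: 23 4-{(2R)-3-hydroxy-2-[5-(methoxymethoxy)-2,2-dimethyl-2H-chromen-6-yl]propyl}-2-(3-methylbut-2-en-1-yl)benzene-1,3-diol
Conditions: TBAF (2.2 equiv), AcOH (2.2 equiv), THF, 0 °C
Reagents that add atoms: none
Why: Fluoride cleaves both aryl Si–O bonds rapidly while acetic acid buffers the phenoxides; the MOM ether and the primary alcohol are untouched.

Step 13
Reactants: 23 the (R)-triol from step 12
Product: 24 (3R)-3-[5-(methoxymethoxy)-2,2-dimethyl-2H-chromen-6-yl]-8-(3-methylbut-2-en-1-yl)-3,4-dihydro-2H-chromen-7-ol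
Conditions: PPh3, DIAD, THF (high dilution), 0 °C → rt
Reagents that add atoms: none
Why: Intramolecular Mitsunobu etherification: the primary alcohol is activated as its alkoxyphosphonium ion and displaced by the C8a phenol in a 6-exo-tet closure. The C7 phenol can react only intermolecularly, which dilution suppresses, and the C2' oxygen is blocked as its MOM ether, so the five-membered closure is impossible; C3 keeps its configuration because it is not a reacting centre.

Step 14
Reactants: 24 the (R)-MOM-protected isoflavan from step 13
Product: 25 (3R)-3-(5-hydroxy-2,2-dimethyl-2H-chromen-6-yl)-8-(3-methylbut-2-en-1-yl)-3,4-dihydro-2H-chromen-7-ol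
Conditions: HCl (conc. aq., cat.), MeOH/THF, rt → 40 °C
Reagents that add atoms: none
Why: Acid-catalysed acetal exchange with methanol removes the MOM group; C3 has no acidifying neighbour and cannot epimerise. Dilute acid at moderate temperature is chosen because the ortho-prenyl phenol and the chromene tolerate it only for a limited time.

## Compound list

1 | cyclohexane-1,3-dione | O=C1CCCC(=O)C1 | starting material
2 | 3-methylbut-2-enal (prenal) | CC(C)=CC=O | starting material
3 | 2,2-dimethyl-7,8-dihydro-2H-chromen-5(6H)-one | CC1(C)C=CC2=C(CCCC2=O)O1 | intermediate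
4 | 2,2-dimethyl-6-(phenylselanyl)-7,8-dihydro-2H-chromen-5(6H)-one (racemic, not isolated) | CC1(C)C=CC2=C(CCC([Se]c3ccccc3)C2=O)O1 | intermediate
5 | 2,2-dimethyl-2H-chromen-5-ol | CC1(C)C=Cc2c(O)cccc2O1 | intermediate
6 | 5-(methoxymethoxy)-2,2-dimethyl-2H-chromene | COCOc1cccc2c1C=CC(C)(C)O2 | intermediate
7 | resorcinol (benzene-1,3-diol) | Oc1cccc(O)c1 | starting material
8 | 1,3-bis(methoxymethoxy)benzene | COCOc1cccc(OCOC)c1 | intermediate
9 | 1-bromo-3-methylbut-2-ene (prenyl bromide) | CC(C)=CCBr | starting material
10 | [2,6-bis(methoxymethoxy)phenyl]lithium (not isolated) | [Li]c1c(OCOC)cccc1OCOC | intermediate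
11 | 1,3-bis(methoxymethoxy)-2-(3-methylbut-2-en-1-yl)benzene | CC(C)=CCc1c(OCOC)cccc1OCOC | intermediate
12 | [2,4-bis(methoxymethoxy)-3-(3-methylbut-2-en-1-yl)phenyl]lithium (not isolated) | [Li]c1ccc(OCOC)c(CC=C(C)C)c1OCOC | intermediate
13 | 1-bromo-2,4-bis(methoxymethoxy)-3-(3-methylbut-2-en-1-yl)benzene | CC(C)=CCc1c(OCOC)ccc(Br)c1OCOC | intermediate
14 | 4-bromo-2-(3-methylbut-2-en-1-yl)benzene-1,3-diol | CC(C)=CCc1c(O)ccc(Br)c1O | intermediate
15 | 1-bromo-2,4-bis[(tert-butyldimethylsilyl)oxy]-3-(3-methylbut-2-en-1-yl)benzene (ring A aryl bromide) | CC(C)=CCc1c(O[Si](C)(C)C(C)(C)C)ccc(Br)c1O[Si](C)(C)C(C)(C)C | intermediate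
16 | vinylboronic acid pinacol ester (2-ethenyl-4,4,5,5-tetramethyl-1,3,2-dioxaborolane) | C=CB1OC(C)(C)C(C)(C)O1 | starting material
17 | [5-(methoxymethoxy)-2,2-dimethyl-2H-chromen-6-yl]lithium (ring B aryllithium, not isolated) | [Li]c1ccc2c(c1OCOC)C=CC(C)(C)O2 | intermediate
18 | lithium 2-ethenyl-2-[5-(methoxymethoxy)-2,2-dimethyl-2H-chromen-6-yl]-4,4,5,5-tetramethyl-1,3,2-dioxaborolan-2-uide (not isolated) | [Li+].C=C[B-]1(OC(C)(C)C(C)(C)O1)c1ccc2c(c1OCOC)C=CC(C)(C)O2 | intermediate
19 | 2-[(1R)-2-{2,4-bis[(tert-butyldimethylsilyl)oxy]-3-(3-methylbut-2-en-1-yl)phenyl}-1-[5-(methoxymethoxy)-2,2-dimethyl-2H-chromen-6-yl]ethyl]-4,4,5,5-tetramethyl-1,3,2-dioxaborolane | CC(C)=CCc1c(O[Si](C)(C)C(C)(C)C)ccc(C[C@@H](B2OC(C)(C)C(C)(C)O2)c2ccc3c(c2OCOC)C=CC(C)(C)O3)c1O[Si](C)(C)C(C)(C)C | intermediate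
20 | lithium 2-(chloromethyl)-2-[(1R)-2-{2,4-bis[(tert-butyldimethylsilyl)oxy]-3-(3-methylbut-2-en-1-yl)phenyl}-1-[5-(methoxymethoxy)-2,2-dimethyl-2H-chromen-6-yl]ethyl]-4,4,5,5-tetramethyl-1,3,2-dioxaborolan-2-uide (not isolated) | [Li+].ClC[B-]1(OC(C)(C)C(C)(C)O1)[C@H](Cc1ccc(O[Si](C)(C)C(C)(C)C)c(CC=C(C)C)c1O[Si](C)(C)C(C)(C)C)c1ccc2c(c1OCOC)C=CC(C)(C)O2 | intermediate
21 | 2-[(2R)-3-{2,4-bis[(tert-butyldimethylsilyl)oxy]-3-(3-methylbut-2-en-1-yl)phenyl}-2-[5-(methoxymethoxy)-2,2-dimethyl-2H-chromen-6-yl]propyl]-4,4,5,5-tetramethyl-1,3,2-dioxaborolane | CC(C)=CCc1c(O[Si](C)(C)C(C)(C)C)ccc(C[C@@H](CB2OC(C)(C)C(C)(C)O2)c2ccc3c(c2OCOC)C=CC(C)(C)O3)c1O[Si](C)(C)C(C)(C)C | intermediate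
22 | (2R)-3-{2,4-bis[(tert-butyldimethylsilyl)oxy]-3-(3-methylbut-2-en-1-yl)phenyl}-2-[5-(methoxymethoxy)-2,2-dimethyl-2H-chromen-6-yl]propan-1-ol | CC(C)=CCc1c(O[Si](C)(C)C(C)(C)C)ccc(C[C@@H](CO)c2ccc3c(c2OCOC)C=CC(C)(C)O3)c1O[Si](C)(C)C(C)(C)C | intermediate
23 | 4-{(2R)-3-hydroxy-2-[5-(methoxymethoxy)-2,2-dimethyl-2H-chromen-6-yl]propyl}-2-(3-methylbut-2-en-1-yl)benzene-1,3-diol | CC(C)=CCc1c(O)ccc(C[C@@H](CO)c2ccc3c(c2OCOC)C=CC(C)(C)O3)c1O | intermediate
24 | (3R)-3-[5-(methoxymethoxy)-2,2-dimethyl-2H-chromen-6-yl]-8-(3-methylbut-2-en-1-yl)-3,4-dihydro-2H-chromen-7-ol | CC(C)=CCc1c(O)ccc2c1OC[C@@H](c1ccc3c(c1OCOC)C=CC(C)(C)O3)C2 | intermediate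
25 | (3R)-3-(5-hydroxy-2,2-dimethyl-2H-chromen-6-yl)-8-(3-methylbut-2-en-1-yl)-3,4-dihydro-2H-chromen-7-ol (CNP0263294.2) | CC(C)=CCc1c(O)ccc2c1OC[C@@H](c1ccc3c(c1O)C=CC(C)(C)O3)C2 | target

## Step count and least certain steps

Total: 14 steps. Longest linear sequence: 11 steps (steps 4 to 14, from resorcinol 7). The ring B branch (steps 1 to 3) joins at step 9.

**Step 9 (key step).** The likely failures are slow oxidative addition into the electron-rich C–Br bond flanked by a silyloxy group, with direct Suzuki-type transfer of ring B or the vinyl group overtaking the conjunctive pathway, and erosion of facial control because both partners carry ortho substituents. Fallback: a lithiation–borylation that forms C3–C1' by the same kind of 1,2-shift, but with C4–C4a already in place and the stereocentre set by a stoichiometric chiral diamine. It sets out from 15 and 6 and returns at 19.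

Stille coupling of 15 with Bu3SnCH=CH2 (Pd(PPh3)4, toluene, 100 °C) gives 1-ethenyl-2,4-bis[(tert-butyldimethylsilyl)oxy]-3-(3-methylbut-2-en-1-yl)benzene F1. Hydroboration with 9-BBN, which takes the monosubstituted styrene alkene and leaves the trisubstituted prenyl alkene, followed by NaBO3 oxidation gives 2-{2,4-bis[(tert-butyldimethylsilyl)oxy]-3-(3-methylbut-2-en-1-yl)phenyl}ethan-1-ol F2. N,N-Diisopropylcarbamoyl chloride with Et3N converts F2 into the corresponding 2-arylethyl N,N-diisopropylcarbamate F3.

Separately, 6 is lithiated as in step 9 and quenched with 2-isopropoxy-4,4,5,5-tetramethyl-1,3,2-dioxaborolane to give the isolable 2-[5-(methoxymethoxy)-2,2-dimethyl-2H-chromen-6-yl]-4,4,5,5-tetramethyl-1,3,2-dioxaborolane F4. Asymmetric deprotonation of F3 alpha to oxygen with s-BuLi and the appropriate sparteine antipode (Et2O, −78 °C), addition of F4 and warming (MgBr2 in MeOH if the shift is slow) move ring B from boron to carbon with loss of the carbamate and give 19.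

**Step 6.** The likely failure is deprotonation at the benzylic-allylic CH2 of the prenyl group instead of ring metalation, leading to alkene migration or bromination in the side chain. Fallback: install both halogens before the prenyl group. It sets out from 8 and returns at 13.

Lithiation of 8 as in step 5 and quenching with I2 gives 2-iodo-1,3-bis(methoxymethoxy)benzene F5. NBS in MeCN at 0 °C, with no alkene present, brominates the position ortho to one MOM ether and para to the other, giving 1-bromo-3-iodo-2,4-bis(methoxymethoxy)benzene F6. Selective iodine–magnesium exchange with i-PrMgCl·LiCl (THF, −40 °C → −20 °C; the iodide between two oxygens reacts well before the bromide), then CuI (cat.) and 9, gives 13.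

**Step 10.** The likely failure is incomplete capture of the short-lived LiCH2Cl by the hindered secondary boronic ester, which is flanked by an ortho-substituted aryl group, so that unchanged 19 is recovered. Fallback: a stable, preformed carbenoid followed by hydride displacement. It sets out from 19 and returns at 21.

LiCHCl2 (from CH2Cl2 and n-BuLi, THF, −100 °C) is added to 19, and ZnCl2 promotes the 1,2-shift on warming. This gives the alpha-chloro boronic ester 2-[(2R)-1-chloro-3-{2,4-bis[(tert-butyldimethylsilyl)oxy]-3-(3-methylbut-2-en-1-yl)phenyl}-2-[5-(methoxymethoxy)-2,2-dimethyl-2H-chromen-6-yl]propyl]-4,4,5,5-tetramethyl-1,3,2-dioxaborolane F7, a mixture at the chlorine-bearing carbon, which is of no consequence. LiBHEt3 then adds hydride to boron and a 1,2-hydride shift expels chloride to give 21.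

**Step 13.** The likely failures are elimination from the activated primary alcohol toward the 2-arylallyl alkene and intermolecular etherification through the free C7 phenol, because the C8a phenol is hindered by the neighbouring prenyl group. Fallback: a fluoride-triggered Williamson closure in which only the C8a oxygen can reach the leaving group. It sets out from 22 and returns at 24, bypassing 23.

MsCl and Et3N (CH2Cl2, 0 °C) convert 22 into (2R)-3-{2,4-bis[(tert-butyldimethylsilyl)oxy]-3-(3-methylbut-2-en-1-yl)phenyl}-2-[5-(methoxymethoxy)-2,2-dimethyl-2H-chromen-6-yl]propyl methanesulfonate F8. TBAF in THF then removes both silyl groups, and the C8a phenoxide displaces the mesylate in a 6-exo-tet closure to give 24.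

**Step 14.** The likely failures are acid-induced cyclisation of the prenyl group onto the C7 hydroxyl and solvent addition across the chromene alkene before the MOM ether is fully cleaved. Fallback: replace protic hydrolysis by buffered silyl transfer through an isolable silyl ether. It sets out from 24 and returns at 25.

TMSOTf and 2,2′-bipyridyl (CH2Cl2, 0 °C) convert the aryl MOM ether into the aryl trimethylsilyl ether and silylate the free C7 phenol, giving (3R)-8-(3-methylbut-2-en-1-yl)-7-[(trimethylsilyl)oxy]-3-{2,2-dimethyl-5-[(trimethylsilyl)oxy]-2H-chromen-6-yl}-3,4-dihydro-2H-chromene F9. Water, or K2CO3 in MeOH at rt, hydrolyses both Si–O bonds to give 25.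

## Further compounds

F1 | step 9 | 1-ethenyl-2,4-bis[(tert-butyldimethylsilyl)oxy]-3-(3-methylbut-2-en-1-yl)benzene | C=Cc1ccc(O[Si](C)(C)C(C)(C)C)c(CC=C(C)C)c1O[Si](C)(C)C(C)(C)C
F2 | step 9 | 2-{2,4-bis[(tert-butyldimethylsilyl)oxy]-3-(3-methylbut-2-en-1-yl)phenyl}ethan-1-ol | OCCc1ccc(O[Si](C)(C)C(C)(C)C)c(CC=C(C)C)c1O[Si](C)(C)C(C)(C)C
F3 | step 9 | 2-{2,4-bis[(tert-butyldimethylsilyl)oxy]-3-(3-methylbut-2-en-1-yl)phenyl}ethyl N,N-diisopropylcarbamate | CC(C)N(C(C)C)C(=O)OCCc1ccc(O[Si](C)(C)C(C)(C)C)c(CC=C(C)C)c1O[Si](C)(C)C(C)(C)C
F4 | step 9 | 2-[5-(methoxymethoxy)-2,2-dimethyl-2H-chromen-6-yl]-4,4,5,5-tetramethyl-1,3,2-dioxaborolane | COCOc1c(B2OC(C)(C)C(C)(C)O2)ccc2c1C=CC(C)(C)O2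
F5 | step 6 | 2-iodo-1,3-bis(methoxymethoxy)benzene | COCOc1cccc(OCOC)c1I
F6 | step 6 | 1-bromo-3-iodo-2,4-bis(methoxymethoxy)benzene | COCOc1ccc(Br)c(OCOC)c1I
F7 | step 10 | 2-[(2R)-1-chloro-3-{2,4-bis[(tert-butyldimethylsilyl)oxy]-3-(3-methylbut-2-en-1-yl)phenyl}-2-[5-(methoxymethoxy)-2,2-dimethyl-2H-chromen-6-yl]propyl]-4,4,5,5-tetramethyl-1,3,2-dioxaborolane (mixture at C1) | CC(C)=CCc1c(O[Si](C)(C)C(C)(C)C)ccc(C[C@@H](C(Cl)B2OC(C)(C)C(C)(C)O2)c2ccc3c(c2OCOC)C=CC(C)(C)O3)c1O[Si](C)(C)C(C)(C)C
F8 | step 13 | (2R)-3-{2,4-bis[(tert-butyldimethylsilyl)oxy]-3-(3-methylbut-2-en-1-yl)phenyl}-2-[5-(methoxymethoxy)-2,2-dimethyl-2H-chromen-6-yl]propyl methanesulfonate | CC(C)=CCc1c(O[Si](C)(C)C(C)(C)C)ccc(C[C@@H](COS(C)(=O)=O)c2ccc3c(c2OCOC)C=CC(C)(C)O3)c1O[Si](C)(C)C(C)(C)C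
F9 | step 14 | (3R)-8-(3-methylbut-2-en-1-yl)-7-[(trimethylsilyl)oxy]-3-{2,2-dimethyl-5-[(trimethylsilyl)oxy]-2H-chromen-6-yl}-3,4-dihydro-2H-chromene | CC(C)=CCc1c(O[Si](C)(C)C)ccc2c1OC[C@@H](c1ccc3c(c1O[Si](C)(C)C)C=CC(C)(C)O3)C2
A1 | alternative 1 | (3R)-3-[5-(methoxymethoxy)-2,2-dimethyl-2H-chromen-6-yl]-8-(3-methylbut-2-en-1-yl)chromane-2,7-diol (lactol, anomeric mixture at C2) | CC(C)=CCc1c(O)ccc2c1OC(O)[C@@H](c1ccc3c(c1OCOC)C=CC(C)(C)O3)C2
A2 | alternative 1 | 2-[5-(methoxymethoxy)-2,2-dimethyl-2H-chromen-6-yl]prop-2-enal | C=C(C=O)c1ccc2c(c1OCOC)C=CC(C)(C)O2
A3 | alternative 1 | 2-(3-methylbut-2-en-1-yl)benzene-1,3-diol (2-prenylresorcinol) | CC(C)=CCc1c(O)cccc1O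
A4 | alternative 2 | methyl cis-2-{2,4-bis[(tert-butyldimethylsilyl)oxy]-3-(3-methylbut-2-en-1-yl)phenyl}-2,3-dihydrobenzofuran-3-carboxylate carrying the fused 2,2-dimethyl-2H-pyran of ring B (temporary furan ring) | COC(=O)[C@H]1c2ccc3c(c2O[C@H]1c1ccc(O[Si](C)(C)C(C)(C)C)c(CC=C(C)C)c1O[Si](C)(C)C(C)(C)C)C=CC(C)(C)O3
A5 | alternative 2 | methyl 2-diazo-2-[5-({2,4-bis[(tert-butyldimethylsilyl)oxy]-3-(3-methylbut-2-en-1-yl)phenyl}methoxy)-2,2-dimethyl-2H-chromen-6-yl]acetate | COC(=O)C(=[N+]=[N-])c1ccc2c(c1OCc1ccc(O[Si](C)(C)C(C)(C)C)c(CC=C(C)C)c1O[Si](C)(C)C(C)(C)C)C=CC(C)(C)O2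
A6 | alternative 3 | (3R)-7-(methoxymethoxy)-3-[5-(methoxymethoxy)-2,2-dimethyl-2H-chromen-6-yl]-8-(3-methylbut-2-en-1-yl)chroman-2-one | CC(C)=CCc1c(OCOC)ccc2c1OC(=O)[C@@H](c1ccc3c(c1OCOC)C=CC(C)(C)O3)C2
A7 | alternative 3 | 3-(methoxymethoxy)-6-methylidene-2-(3-methylbut-2-en-1-yl)cyclohexa-2,4-dien-1-one (ring A ortho-quinone methide) | C=C1C=CC(OCOC)=C(CC=C(C)C)C1=O
A8 | alternative 3 | 4-nitrophenyl 2-[5-(methoxymethoxy)-2,2-dimethyl-2H-chromen-6-yl]acetate | O=C(Cc1ccc2c(c1OCOC)C=CC(C)(C)O2)Oc1ccc([N+](=O)[O-])cc1
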